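Readings and results are calculated from invented constants.

Whatever is charged stays in the closed flask, so the fractions of the substrate charge add up to one, and target can be pinned at both ends of a run: by its early rate and by the level at which it stalls, the two joined by an exponential approach.

| setting | cedar | alder | birch | south | south-west | west | east |
|---|---|---|---|---|---|---|---|
| substrate | 1.5 M | 1.5 M | 3 M | 1.5 M | 1.5 M | 1.5 M | 1.5 M |
| first nucleophile | 0.45 M | 1.8 M | 0.90 M | 0.900 M | 0.900 M | 0.900 M | 0.900 M |
| gas | 73 mM (held) | 73 mM (held) | 73 mM (held) | 73 mM (held) | 73 mM (held) | 73 mM (held) | 73 mM (held) |
| temperature | 48 °C | 64 °C | 48 °C | 40 °C |  | 70 °C | 55 °C |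
| remark | run made earlier | run made earlier | run made earlier |  | at 40 °C until 4.0 h, from then on at 70 °C |  |  |
| time |  |  |  | 5.0 h | 5.0 h | 5.0 h | 5.0 h |

- cedar (time / h: target / %): 1.50: 2.5; 3.00: 4.7; 5.00: 5.7; 6.00: 5.0
- alder (time / min: target / %): 15.0: 15.7; 40.0: 30.6; 80.0: 38.3; 120: 42.7
- birch (time / h: target / %): 0.500: 4.2; 1.00: 8.6; 2.50: 12.4; 6.00: 17.6

(readings scatter by 1 percentage point)

- at the start none of the gas is in solution

* the flask with the highest amount of target, in percent of the substrate charged ("all alike" if they lie within 1.5 percentage points) (south / south-west / west / east / all alike)
* final target, as a percentage of the substrate charged, in south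
* final target, as a percentage of the substrate charged, in south-west
* final target, as a percentage of the substrate charged, in west
* final target, as a percentage of the substrate charged, in east

Two views dispute how those ends move with temperature. The forecast holds that “target formation and loss have similar activation energy”, so its level barely moves, and it gives 11 % in south, 15 % in south-west, 19 % in west and 17.5 % in east, with west highest.

My own view is steep. Cedar and alder carry the substrate charge of the asked flasks, so I compare those two and leave birch aside, assuming that the rate scales with first nucleophile. The first reading over its time, per molar of first nucleophile, is 9.42 times higher in alder than in cedar, and this factor is the temperature gain, a temperature coefficient of the mean rate up to the first reading; it is a rough reading and no initial rate, for it leans on cedar's 2.5 % with a scatter of 1 percentage point. The stall level per molar, read from cedar's reading at 5.00 h and alder's at 120 min, rises by a factor of 1.87, less than the gain, but it does rise, and alder is still climbing, so my hot levels lean low.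

Spreading both factors evenly over temperature, south has a rate of 0.0109 /h and a level of 8.33 %, and it needs 7.64 h to approach that level, longer than its 5.0 h, so I expect 3.99 %. West has a level of 27.0 % and a rate of 0.728 /h, so it approaches in 0.371 h, which is shorter than the hot hour of south-west. That gives 27.0 % in west and 25.4 % in south-west. The same steps give 14.2 % in east.

South gives 2.86 %, south-west 28.9 %, west 43.3 % and east 19.3 %, so west leads as both views said. The steep view lands closer in south, south-west and west, and the level view keeps the middle temperature, east.

    substrate ⇌ intermediate (K = 0.0140, k = 0.0760 /h, Ea = 96.0 kJ/mol, ΔH = 8.00 kJ/mol)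
    first nucleophile + intermediate → target (k = 46.0 /M/h, Ea = 47.0 kJ/mol)
    second nucleophile + intermediate → other capture product (k = 8900 /M/h, Ea = 46.0 kJ/mol)
    substrate + intermediate → side product (k = 0.0200 /M/h, Ea = 79.0 kJ/mol)
    target ⇌ isomer of the product (K = 0.620, k = 0.0350 /h, Ea = 116 kJ/mol, ΔH = −25.0 kJ/mol)
    gas ⇌ second nucleophile, rate k6*(csat - [second nucleophile]) (kL = 3.30 /h)
    (constants at 40 °C)

The gain gives 2.72 % for south at 2.50 h against 1.85 %, and 1.45 % for south-west read at 80 min against 1.23 %. In south-west at 5.00 h, capture of intermediate gives second nucleophile a half-life of 0.46 min, shorter than the 12.6 min of its refill from gas. Second nucleophile stands there at 0.00254 M, down from 0.0493 M at 4.00 h.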